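The flavone is disconnected across O1–C8a, C4–C4a and O1–C2. Ring A carries the ring-C oxygen O1 (on C8a) and the C4 carbonyl (on C4a) on adjacent carbons, with the C5 oxygen beside C4a and the benzyl-bearing C8 beside C8a, so the C4a–C8a edge is treated as a 3-alkoxyaryne. In one fluoride-triggered operation this aryne inserts into the carboxyl C–O bond of an arylpropiolic acid and the liberated phenoxide closes ring C, giving the tetramethyl ether of the target. The aryne precursor is a pentasubstituted ortho-silylaryl triflate, reached from a salicylaldehyde by aryl Grignard addition, ionic deoxygenation and carbamate-directed silylation; global demethylation ends the route.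

Key step: step 6

Remark on the chemistry: flavone numbering (O1, C2–C4, C4a, C5–C8, C8a) is used for ring atoms; 2 is taken as the commercial THF solution; carbinol 3 is racemic, its stereocentre is removed in step 2, and the target is achiral.

Step 1
Reactants: 1 2-hydroxy-4,6-dimethoxybenzaldehyde; 2 4-methoxyphenylmagnesium bromide
Product: 3 2-[hydroxy(4-methoxyphenyl)methyl]-3,5-dimethoxyphenol (racemic)
Conditions: 2 (2.5 equiv), THF, 0 °C to rt; cold aq. NH4Cl; crude 3 taken on at once
Reagents that add atoms: none
Why: Grignard 1,2-addition to the aldehyde, in which the first equivalent deprotonates the phenol and the chelated magnesium phenoxide still accepts the aryl nucleophile at the formyl carbon, the new carbinol centre being formed racemic and erased in step 2.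

Step 2
Reactants: 3 2-[hydroxy(4-methoxyphenyl)methyl]-3,5-dimethoxyphenol
Product: 4 3,5-dimethoxy-2-(4-methoxybenzyl)phenol
Conditions: Et3SiH (5 equiv), TFA (3 equiv), CH2Cl2, 0 °C
Reagents that add atoms: none
Why: Ionic hydrogenation, in which acid ionises the doubly activated benzhydrol to a stabilised diarylmethyl cation (protonated ortho-quinone methide) that takes hydride from the silane held in excess.

Step 3
Reactants: 4 3,5-dimethoxy-2-(4-methoxybenzyl)phenol
Product: 5 3,5-dimethoxy-2-(4-methoxybenzyl)phenyl N-isopropylcarbamate
Conditions: i-PrNCO (1.5 equiv), Et3N (cat.), CH2Cl2, rt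
Reagents that add atoms: isopropyl isocyanate, CC(C)N=C=O
Why: Base-catalysed addition of the phenol to an isocyanate (carbamoylation) installs a strong ortho-directing group that can later be removed under mild conditions.

Step 4
Reactants: 5 3,5-dimethoxy-2-(4-methoxybenzyl)phenyl N-isopropylcarbamate
Product: 9 3,5-dimethoxy-2-(4-methoxybenzyl)-6-(trimethylsilyl)phenyl N-isopropylcarbamate, via N-silyl carbamate 6 (not isolated), via aryllithium 7 (not isolated), via doubly silylated carbamate 8 (not isolated)
Conditions: TMSOTf (1.1 equiv), TMEDA (1.1 equiv), Et2O, 0 °C to rt; n-BuLi (2.2 equiv), TMEDA (2 equiv), −78 °C; TMSCl (3 equiv), −78 °C to rt; aq. NaHSO4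
Reagents that add atoms: chlorotrimethylsilane, C[Si](C)(C)Cl
Why: Directed ortho-metalation, in which the N-silylated carbamate and the neighbouring methoxy group together direct lithiation to the one free ring position ortho to the carbamate, low temperature and the alkyllithium/TMEDA base favouring this site over the benzylic CH2 and over the C–H between the two methoxy groups, after which the chlorosilane quenches the aryllithium and the N–Si bond is hydrolysed on work-up.

Step 5
Reactants: 9 3,5-dimethoxy-2-(4-methoxybenzyl)-6-(trimethylsilyl)phenyl N-isopropylcarbamate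
Product: 11 3,5-dimethoxy-2-(4-methoxybenzyl)-6-(trimethylsilyl)phenyl trifluoromethanesulfonate, via silylphenol 10 (not isolated)
Conditions: DBU (1.5 equiv), Et2NH (1.3 equiv), MeCN, 40 °C; then PhNTf2 (1.5 equiv), rt
Reagents that add atoms: N-phenylbis(trifluoromethanesulfonimide), O=S(=O)(N(c1ccccc1)S(=O)(=O)C(F)(F)F)C(F)(F)F
Why: The N–H carbamate should be cleaved by base-induced elimination of isopropyl isocyanate (E1cB, the isocyanate being trapped by diethylamine as a urea) and the hindered phenoxide sulfonylated in the same flask by the mild triflyl donor, so that the desilylation-prone silylphenol is never isolated.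

Step 6
Reactants: 11 3,5-dimethoxy-2-(4-methoxybenzyl)-6-(trimethylsilyl)phenyl trifluoromethanesulfonate; 12 3-(4-methoxyphenyl)propiolic acid
Product: 15 5,7-dimethoxy-8-(4-methoxybenzyl)-2-(4-methoxyphenyl)-4H-chromen-4-one, via aryne 13 (not isolated), via hydroxyaryl ynone 14 (not isolated)
Conditions: 12 (1.5 equiv), CsF (5 equiv), THF, rt (cesium carboxylate pre-formed); then 11, sealed tube, 120 °C
Reagents that add atoms: none
Why: Proposed new method: fluoride attack at silicon expels triflate to give aryne 13 (C4a≡C8a), the cesium propiolate adds through oxygen at C8a, the C4a carbanion attacks its own ester carbonyl through a four-membered transition state (1,3 O-to-C acyl shift, net insertion into the carboxyl C–O bond) to release phenoxide 14, and this phenoxide adds to the ynone carbon bearing the anisyl group, with protonation at C3 by the bifluoride that holds the acid proton completing the flavone. The closest known reaction types are fluoride-induced aryne insertion into the C–O bond of carboxylic acids, which gives ortho-hydroxyaryl ketones, and base-mediated cyclisation of ortho-hydroxyaryl ynones to flavones, and the proposal is to merge them on an arylpropiolic acid and a pentasubstituted aryne. Ring C closes by 6-endo-dig oxa-Michael addition, forming O1–C2 after O1–C8a and C4–C4a, and no stereocentre is created. The step needs carboxylate addition at C8a and not C4a, which the C5 methoxy group should secure because its inductive withdrawal polarises the aryne towards attack at the distal carbon and places the carbanion beside oxygen, an effect expected to outweigh the hindrance of the C8 benzyl group and the weaker opposing bias of the C7 methoxy group. Acyl transfer must outrun protonation of the aryl anion, hence aprotic THF at high temperature, the acid present as its cesium salt and sparingly soluble CsF keeping the aryne concentration low. Closure in the 6-endo sense is expected over 5-exo closure to an aurone because under aprotic, reversible conditions the conjugated pyranone is the thermodynamic product.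

Step 7
Reactants: 15 5,7-dimethoxy-8-(4-methoxybenzyl)-2-(4-methoxyphenyl)-4H-chromen-4-one
Product: 16 5,7-dihydroxy-8-(4-hydroxybenzyl)-2-(4-hydroxyphenyl)-4H-chromen-4-one
Conditions: BBr3 (10 equiv), CH2Cl2, −78 °C to rt; MeOH then water, 0 °C
Reagents that add atoms: none
Why: Boron tribromide demethylation of aryl methyl ethers, in which each ether oxygen coordinates boron and bromide removes the methyl group by SN2, the C5 ether being helped by chelation to the C4 carbonyl and the low temperature sparing the diarylmethane link.

Compound list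
1 | 2-hydroxy-4,6-dimethoxybenzaldehyde | COc1cc(O)c(C=O)c(OC)c1 | starting material
2 | 4-methoxyphenylmagnesium bromide | COc1ccc([Mg]Br)cc1 | starting material
3 | 2-[hydroxy(4-methoxyphenyl)methyl]-3,5-dimethoxyphenol (racemic) | COc1ccc(C(O)c2c(O)cc(OC)cc2OC)cc1 | intermediate
4 | 3,5-dimethoxy-2-(4-methoxybenzyl)phenol | COc1ccc(Cc2c(O)cc(OC)cc2OC)cc1 | intermediate
5 | 3,5-dimethoxy-2-(4-methoxybenzyl)phenyl N-isopropylcarbamate | COc1ccc(Cc2c(OC(=O)NC(C)C)cc(OC)cc2OC)cc1 | intermediate
6 | 3,5-dimethoxy-2-(4-methoxybenzyl)phenyl N-isopropyl-N-(trimethylsilyl)carbamate | COc1ccc(Cc2c(OC(=O)N(C(C)C)[Si](C)(C)C)cc(OC)cc2OC)cc1 | intermediate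
7 | [2-[(N-isopropyl-N-trimethylsilyl)carbamoyloxy]-4,6-dimethoxy-3-(4-methoxybenzyl)phenyl]lithium | COc1ccc(Cc2c(OC)cc(OC)c([Li])c2OC(=O)N(C(C)C)[Si](C)(C)C)cc1 | intermediate
8 | 3,5-dimethoxy-2-(4-methoxybenzyl)-6-(trimethylsilyl)phenyl N-isopropyl-N-(trimethylsilyl)carbamate | COc1ccc(Cc2c(OC)cc(OC)c([Si](C)(C)C)c2OC(=O)N(C(C)C)[Si](C)(C)C)cc1 | intermediate
9 | 3,5-dimethoxy-2-(4-methoxybenzyl)-6-(trimethylsilyl)phenyl N-isopropylcarbamate | COc1ccc(Cc2c(OC)cc(OC)c([Si](C)(C)C)c2OC(=O)NC(C)C)cc1 | intermediate
10 | 3,5-dimethoxy-2-(4-methoxybenzyl)-6-(trimethylsilyl)phenol (formed as its DBU salt) | COc1ccc(Cc2c(OC)cc(OC)c([Si](C)(C)C)c2O)cc1 | intermediate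
11 | 3,5-dimethoxy-2-(4-methoxybenzyl)-6-(trimethylsilyl)phenyl trifluoromethanesulfonate | COc1ccc(Cc2c(OC)cc(OC)c([Si](C)(C)C)c2OS(=O)(=O)C(F)(F)F)cc1 | intermediate
12 | 3-(4-methoxyphenyl)propiolic acid | COc1ccc(cc1)C#CC(=O)O | starting material
13 | 3,5-dimethoxy-6-(4-methoxybenzyl)benzyne (1,2-didehydrobenzene) | COc1ccc(CC2=C(OC)C=C(OC)C#C2)cc1 | intermediate
14 | 1-[2-hydroxy-4,6-dimethoxy-3-(4-methoxybenzyl)phenyl]-3-(4-methoxyphenyl)prop-2-yn-1-one (formed as its cesium phenoxide) | COc1ccc(C#CC(=O)c2c(OC)cc(OC)c(Cc3ccc(OC)cc3)c2O)cc1 | intermediate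
15 | 5,7-dimethoxy-8-(4-methoxybenzyl)-2-(4-methoxyphenyl)-4H-chromen-4-one | COc1ccc(cc1)-c1cc(=O)c2c(OC)cc(OC)c(Cc3ccc(OC)cc3)c2o1 | intermediate
16 | 5,7-dihydroxy-8-(4-hydroxybenzyl)-2-(4-hydroxyphenyl)-4H-chromen-4-one | O=c1cc(-c2ccc(O)cc2)oc2c(Cc3ccc(O)cc3)c(O)cc(O)c12 | target

Total step count: 7.
Longest linear sequence: 7 steps, from 1 to 16; 2 and 12 are bought.

Steps most likely to fail

Step 6. The aryl anion may be protonated before it reaches the ester carbonyl, which would stop the cascade at an O-aryl propiolate. The carboxylate may also add in the reverse sense under the steric pressure of the benzyl group, the propiolate may decarboxylate at the temperature needed, or the phenoxide may close 5-exo. The fallback uses known chemistry, sets out from phenol 4 and rejoins the route at 15. Ortho-acetylation of 4 with Ac2O and BF3·OEt2 at 80 °C (O-acetylation, then chelation-controlled Fries shift to the position next to the hydroxyl) should give 1-[2-hydroxy-4,6-dimethoxy-3-(4-methoxybenzyl)phenyl]ethan-1-one F1. Claisen–Schmidt condensation of F1 with 4-methoxybenzaldehyde (KOH, EtOH, rt) should give the chalcone (E)-1-[2-hydroxy-4,6-dimethoxy-3-(4-methoxybenzyl)phenyl]-3-(4-methoxyphenyl)prop-2-en-1-one F2. Oxidative cyclisation of F2 with catalytic I2 in DMSO at 130 °C should then deliver 15.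

Step 4. Deprotonation may occur at the diarylmethane CH2 (lateral metalation, possibly followed by carbamoyl migration) or at the ring C–H between the two methoxy groups, so that silicon ends up at the wrong carbon. The fallback fixes the site by halogen–metal exchange, sets out from 4 and comes back at 11, so that the carbamate steps 3 to 5 are bypassed. Amine-directed ortho-bromination of 4 (NBS, catalytic i-Pr2NH, CH2Cl2, −78 to 0 °C) should give 2-bromo-3,5-dimethoxy-6-(4-methoxybenzyl)phenol F3. O-silylation with hexamethyldisilazane (THF, 65 °C) should give [2-bromo-3,5-dimethoxy-6-(4-methoxybenzyl)phenoxy]trimethylsilane F4. Treatment with n-BuLi in THF at −78 °C should exchange bromine for lithium to give [4,6-dimethoxy-3-(4-methoxybenzyl)-2-(trimethylsilyloxy)phenyl]lithium F5. In F5 the silyl group should shift from oxygen to carbon (retro-Brook rearrangement) to give the lithium salt of 10, which Tf2O at −78 °C should trap as 11.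

Step 2. The strongly stabilised benzhydryl cation may alkylate the electron-rich trioxygenated ring of 3 or 4 faster than it takes hydride, leading to oligomeric triarylmethanes. The fallback sets out from 3 and returns at 4: the benzylic C–O bond is cleaved by catalytic hydrogenolysis (H2, Pd/C, EtOAc, rt) under neutral conditions, so that no free cation is generated; no new compound is made.

Further compounds
F1 | step 6 | 1-[2-hydroxy-4,6-dimethoxy-3-(4-methoxybenzyl)phenyl]ethan-1-one | CC(=O)c1c(OC)cc(OC)c(Cc2ccc(OC)cc2)c1O
F2 | step 6 | (E)-1-[2-hydroxy-4,6-dimethoxy-3-(4-methoxybenzyl)phenyl]-3-(4-methoxyphenyl)prop-2-en-1-one | COc1ccc(/C=C/C(=O)c2c(OC)cc(OC)c(Cc3ccc(OC)cc3)c2O)cc1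
F3 | step 4 | 2-bromo-3,5-dimethoxy-6-(4-methoxybenzyl)phenol | COc1ccc(Cc2c(OC)cc(OC)c(Br)c2O)cc1
F4 | step 4 | [2-bromo-3,5-dimethoxy-6-(4-methoxybenzyl)phenoxy]trimethylsilane | COc1ccc(Cc2c(OC)cc(OC)c(Br)c2O[Si](C)(C)C)cc1
F5 | step 4 | [4,6-dimethoxy-3-(4-methoxybenzyl)-2-(trimethylsilyloxy)phenyl]lithium | COc1ccc(Cc2c(OC)cc(OC)c([Li])c2O[Si](C)(C)C)cc1
F0 | step 2 | none | none
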